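The synthesis rests on cutting the two C–H bonds at C7 and C8 of the dihydrodioxine ring. C7 carries the catechol-type aryl group and C8 carries the CH2OH group. Each is bonded to one ring oxygen, and the two are cis, which is the result expected from suprafacial H2 addition to an endocyclic C7=C8 bond. A carboxyl-anchored, iridium-catalysed asymmetric hydrogenation should therefore create both centres, relative and absolute, in one operation. Its precursor is an achiral, planar 3-aryl-1,4-benzodioxine-2-carboxylic acid with a formyl group on the benzo ring. It is built from two 5-hydroxyvanillin units through an α-bromo-β-keto ester, and the aldehyde later becomes the (E)-propenol chain.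

Key step: step 7

Abbreviation: Ar = 3-methoxy-4,5-bis(triisopropylsilyloxy)phenyl.

Remark on locants: the carboxyl (later CH2OH) carbon is C2 of the benzodioxine (lignan C8). It is bonded to O1, and O1 sits on the benzo carbon next to the methoxy carbon. With the acid at C2 and Ar at C3 (lignan C7), the correct benzo locants are therefore 8-methoxy and 6-formyl. The target is cis, (7S,8R) in lignan numbering. The descriptor at C2 changes from S (CO2H, CO2Me) to R (CH2OH) only because the CIP priorities change.

Assumption: the antipode of the spiro ligand that gives the (2S,3S) acid cannot be predicted safely from simpler acrylic acids. It is fixed by one analytical run with each antipode, and the route is written for the matching one.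

Step 1
Reactants: 1 5-hydroxyvanillin (3,4-dihydroxy-5-methoxybenzaldehyde)
Product: 2 3-methoxy-4,5-bis(triisopropylsilyloxy)benzaldehyde
Conditions: TIPSOTf (2.4 equiv), 2,6-lutidine (3.5 equiv), CH2Cl2, 0 °C → rt
Reagents that add atoms: triisopropylsilyl triflate, CC(C)[Si](C(C)C)(C(C)C)OS(=O)(=O)C(F)(F)F
Why: Phenol O-silylation with a silyl triflate and a hindered base should reach even the OH flanked by two ortho oxygens, and aryl TIPS ethers should survive hydrogencarbonate, TFA, Ir/H2, the ylide and DIBAL-H yet still leave under nearly neutral fluoride.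

Step 2
Reactants: 2 3-methoxy-4,5-bis(triisopropylsilyloxy)benzaldehyde; 3 tert-butyl diazoacetate
Product: 4 tert-butyl 3-Ar-3-oxopropanoate
Conditions: NbCl5 (5 mol %), CH2Cl2, 0 °C → rt, slow addition of 3 (1.3 equiv)
Reagents that add atoms: none
Why: In this Roskamp homologation the diazo carbon adds to the Lewis-acid-bound aldehyde and a 1,2-hydride shift with loss of N2 gives the β-keto ester, NbCl5 being the variant best suited to aromatic aldehydes.

Step 3
Reactants: 4 tert-butyl 3-Ar-3-oxopropanoate
Product: 5 tert-butyl 2-bromo-3-Ar-3-oxopropanoate (racemic)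
Conditions: NBS (1.0 equiv), Mg(ClO4)2 (30 mol %), EtOAc, 0 °C → rt, dark
Reagents that add atoms: N-bromosuccinimide, O=C1CCC(=O)N1Br
Why: In this electrophilic α-bromination of a 1,3-dicarbonyl the Mg-chelated enol is far more nucleophilic than the acyl-deactivated, TIPS-shielded arene, so one equivalent of NBS should stop at the monobromide, whose stereocentre is irrelevant because it becomes sp2 in step 5.

Step 4
Reactants: 5 tert-butyl 2-bromo-3-Ar-3-oxopropanoate; 1 5-hydroxyvanillin (1.1 equiv)
Product: 6 tert-butyl 2-(4-formyl-2-hydroxy-6-methoxyphenoxy)-3-Ar-3-oxopropanoate (racemic, handled as a mixture with its ring tautomer)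
Conditions: KHCO3 (1.2 equiv), DMF, 0 °C → rt, Ar
Reagents that add atoms: none
Why: In this Williamson-type SN2 etherification of an α-halo-1,3-dicarbonyl, hydrogencarbonate can ionise only the OH para to the formyl group (about two pK units more acidic than the meta OH), so that oxygen bonds to the future C8, while the bulky tert-butyl ester blocks lactonisation by the remaining phenol.

Step 5
Reactants: 6 tert-butyl 2-(4-formyl-2-hydroxy-6-methoxyphenoxy)-3-Ar-3-oxopropanoate
Product: 9 tert-butyl 6-formyl-8-methoxy-3-Ar-1,4-benzodioxine-2-carboxylate, via cyclic hemiketal 7 (not isolated), via hemiketal trifluoroacetate 8 (not isolated)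
Conditions: (CF3CO)2O (1.5 equiv), pyridine (5 equiv), CH2Cl2, −10 °C → rt
Reagents that add atoms: none
Why: In this activation–elimination of a cyclic hemiketal (lactol-to-enol-ether type) the meta OH adds 6-exo-trig to the aryl ketone, acylation of the phenol in the open tautomer is reversible, and the hemiketal ester ionises to an aryl- and oxygen-stabilised cation that loses the acidic H next to the ester, which should drain the equilibrium into the conjugated dioxine without the dead-end aryl sulfonate that a sulfonyl chloride could give.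

Step 6
Reactants: 9 tert-butyl 6-formyl-8-methoxy-3-Ar-1,4-benzodioxine-2-carboxylate
Product: 10 6-formyl-8-methoxy-3-Ar-1,4-benzodioxine-2-carboxylic acid
Conditions: TFA–CH2Cl2 (1:4), 0 °C → rt, short contact, toluene azeotrope
Reagents that add atoms: none
Why: Acidolysis of a tert-butyl ester by alkyl–oxygen cleavage and isobutene loss needs neither water nor a nucleophile, so the β-aryloxyacrylate, the formyl group and the aryl TIPS ethers should persist if exposure is kept cold and brief to avoid protodecarboxylation.

Step 7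
Reactants: 10 6-formyl-8-methoxy-3-Ar-1,4-benzodioxine-2-carboxylic acid
Product: 11 (2S,3S)-6-formyl-8-methoxy-3-Ar-2,3-dihydro-1,4-benzodioxine-2-carboxylic acid (cis)
Conditions: [Ir(cod)(L*)]BArF (2 mol %; L* = spirobiindane phosphine–oxazoline, SIPHOX type, matching antipode), H2 (30 bar), Et3N (1.0 equiv), MeOH–CH2Cl2 (4:1), 45 °C; cold 5 % aq. citric acid
Reagents that add atoms: none
Why: Proposed new method: the triethylammonium carboxylate of 10 should bind the cationic iridium dihydride as an anionic ligand and hold the neighbouring C2=C3 bond (lignan C8=C7) in the pocket of the spiro P,N ligand, after which migratory insertion, H2 uptake and reductive elimination (Ir(III)/Ir(V) cycle) pass both hydrogens to the same olefin face. The closest known reaction types are the carboxyl-directed Ir/spiro-P,N hydrogenation of α-aryloxy acrylic acids, tetrasubstituted acrylic acids and unsaturated heterocyclic acids, and the Ir- or Rh-catalysed asymmetric hydrogenation of 2-substituted 1,4-benzodioxines, whereas a substrate that is tetrasubstituted, α-aryloxy and β-aryloxy at once is not covered by them. No ring is closed, since the planar dioxine ring is only saturated to the half-chair dihydrodioxine. The cis relation of Ar and CO2H follows from suprafacial delivery to an olefin whose two oxygens are tied cis by the ring, and the absolute configuration at both C2 and C3 is set by the ligand antipode, which selects the face. The step needs enantiofacial selectivity and chemoselectivity for the olefin over ArCHO, and both are secured by the carboxylate anchor at C2, because such catalysts are nearly inert in methanol towards groups that lack an anchor. The carboxylate product has no enolisable ester, so the amine base should not epimerise it.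

Step 8
Reactants: 11 (2S,3S)-6-formyl-8-methoxy-3-Ar-2,3-dihydro-1,4-benzodioxine-2-carboxylic acid; 12 ethyl (triphenylphosphoranylidene)acetate
Product: 14 methyl (2S,3S)-6-[(E)-3-ethoxy-3-oxoprop-1-enyl]-8-methoxy-3-Ar-2,3-dihydro-1,4-benzodioxine-2-carboxylate (cis), via methyl ester aldehyde 13 (not isolated)
Conditions: i) TMSCHN2 (1.05 equiv), PhMe–MeOH (4:1), 0 °C, then evaporate; ii) 12 (1.3 equiv), PhMe, 40 °C
Reagents that add atoms: (trimethylsilyl)diazomethane, C[Si](C)(C)C=[N+]=[N-]
Why: Base-free methylation of the acid by diazomethane released in situ cannot epimerise C2, and the Wittig olefination of the aryl aldehyde with a stabilised, barely basic ylide in an aprotic solvent should give the (E)-cinnamate without touching the α-aryloxy ester.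

Step 9
Reactants: 14 methyl (2S,3S)-6-[(E)-3-ethoxy-3-oxoprop-1-enyl]-8-methoxy-3-Ar-2,3-dihydro-1,4-benzodioxine-2-carboxylate
Product: 15 (E)-3-[(2R,3S)-2-(hydroxymethyl)-8-methoxy-3-Ar-2,3-dihydro-1,4-benzodioxin-6-yl]prop-2-en-1-ol (cis)
Conditions: DIBAL-H (6 equiv), CH2Cl2, −78 → −30 °C; aq. Rochelle salt
Reagents that add atoms: none
Why: In this DIBAL-H reduction of both esters, 1,2-selective hydride delivery turns the cinnamate into the allylic alcohol, and the α-aryloxy ester passes through an aluminium hemiacetal that is reduced further before a free enolisable aldehyde can build up, so both stereocentres should stay untouched.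

Step 10
Reactants: 15 (E)-3-[(2R,3S)-2-(hydroxymethyl)-8-methoxy-3-Ar-2,3-dihydro-1,4-benzodioxin-6-yl]prop-2-en-1-ol
Product: 16 (E)-3-[(2R,3S)-3-(3,4-dihydroxy-5-methoxyphenyl)-2-(hydroxymethyl)-8-methoxy-2,3-dihydro-1,4-benzodioxin-6-yl]prop-2-en-1-ol (cis, lignan 7S,8R; CNP0174261.1)
Conditions: Et3N·3HF (5 equiv), THF, 0 °C → rt, Ar; pH 6 phosphate buffer/EtOAc
Reagents that add atoms: none
Why: Fluoride cleavage of aryl silyl ethers in a slightly acidic medium keeps the liberated para phenol protonated, so no quinone methide can form by expulsion of the C7 aryloxide, and the cis configuration, the cinnamyl alcohol and the air-sensitive catechol should be preserved.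

Compound list
1 | 5-hydroxyvanillin (3,4-dihydroxy-5-methoxybenzaldehyde) | COc1cc(C=O)cc(O)c1O | starting material
2 | 3-methoxy-4,5-bis(triisopropylsilyloxy)benzaldehyde | COc1cc(C=O)cc(O[Si](C(C)C)(C(C)C)C(C)C)c1O[Si](C(C)C)(C(C)C)C(C)C | intermediate
3 | tert-butyl diazoacetate | CC(C)(C)OC(=O)C=[N+]=[N-] | starting material
4 | tert-butyl 3-Ar-3-oxopropanoate | COc1cc(C(=O)CC(=O)OC(C)(C)C)cc(O[Si](C(C)C)(C(C)C)C(C)C)c1O[Si](C(C)C)(C(C)C)C(C)C | intermediate
5 | tert-butyl 2-bromo-3-Ar-3-oxopropanoate (racemic) | COc1cc(C(=O)C(Br)C(=O)OC(C)(C)C)cc(O[Si](C(C)C)(C(C)C)C(C)C)c1O[Si](C(C)C)(C(C)C)C(C)C | intermediate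
6 | tert-butyl 2-(4-formyl-2-hydroxy-6-methoxyphenoxy)-3-Ar-3-oxopropanoate (racemic) | COc1cc(C(=O)C(Oc2c(O)cc(C=O)cc2OC)C(=O)OC(C)(C)C)cc(O[Si](C(C)C)(C(C)C)C(C)C)c1O[Si](C(C)C)(C(C)C)C(C)C | intermediate
7 | tert-butyl 6-formyl-3-hydroxy-8-methoxy-3-Ar-2,3-dihydro-1,4-benzodioxine-2-carboxylate (cyclic hemiketal, racemic diastereomer mixture) | COc1cc(C2(O)Oc3cc(C=O)cc(OC)c3OC2C(=O)OC(C)(C)C)cc(O[Si](C(C)C)(C(C)C)C(C)C)c1O[Si](C(C)C)(C(C)C)C(C)C | intermediate
8 | 3-O-trifluoroacetate of 7 | COc1cc(C2(OC(=O)C(F)(F)F)Oc3cc(C=O)cc(OC)c3OC2C(=O)OC(C)(C)C)cc(O[Si](C(C)C)(C(C)C)C(C)C)c1O[Si](C(C)C)(C(C)C)C(C)C | intermediate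
9 | tert-butyl 6-formyl-8-methoxy-3-Ar-1,4-benzodioxine-2-carboxylate | COc1cc(C2=C(C(=O)OC(C)(C)C)Oc3c(OC)cc(C=O)cc3O2)cc(O[Si](C(C)C)(C(C)C)C(C)C)c1O[Si](C(C)C)(C(C)C)C(C)C | intermediate
10 | 6-formyl-8-methoxy-3-Ar-1,4-benzodioxine-2-carboxylic acid | COc1cc(C2=C(C(=O)O)Oc3c(OC)cc(C=O)cc3O2)cc(O[Si](C(C)C)(C(C)C)C(C)C)c1O[Si](C(C)C)(C(C)C)C(C)C | intermediate
11 | (2S,3S)-6-formyl-8-methoxy-3-Ar-2,3-dihydro-1,4-benzodioxine-2-carboxylic acid (cis) | COc1cc([C@@H]2Oc3cc(C=O)cc(OC)c3O[C@@H]2C(=O)O)cc(O[Si](C(C)C)(C(C)C)C(C)C)c1O[Si](C(C)C)(C(C)C)C(C)C | intermediate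
12 | ethyl (triphenylphosphoranylidene)acetate | CCOC(=O)C=P(c1ccccc1)(c1ccccc1)c1ccccc1 | starting material
13 | methyl (2S,3S)-6-formyl-8-methoxy-3-Ar-2,3-dihydro-1,4-benzodioxine-2-carboxylate (cis) | COc1cc([C@@H]2Oc3cc(C=O)cc(OC)c3O[C@@H]2C(=O)OC)cc(O[Si](C(C)C)(C(C)C)C(C)C)c1O[Si](C(C)C)(C(C)C)C(C)C | intermediate
14 | methyl (2S,3S)-6-[(E)-3-ethoxy-3-oxoprop-1-enyl]-8-methoxy-3-Ar-2,3-dihydro-1,4-benzodioxine-2-carboxylate (cis) | COc1cc([C@@H]2Oc3cc(/C=C/C(=O)OCC)cc(OC)c3O[C@@H]2C(=O)OC)cc(O[Si](C(C)C)(C(C)C)C(C)C)c1O[Si](C(C)C)(C(C)C)C(C)C | intermediate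
15 | (E)-3-[(2R,3S)-2-(hydroxymethyl)-8-methoxy-3-Ar-2,3-dihydro-1,4-benzodioxin-6-yl]prop-2-en-1-ol (cis) | COc1cc([C@@H]2Oc3cc(/C=C/CO)cc(OC)c3O[C@@H]2CO)cc(O[Si](C(C)C)(C(C)C)C(C)C)c1O[Si](C(C)C)(C(C)C)C(C)C | intermediate
16 | CNP0174261.1, (7S,8R)-cis | COc1cc([C@@H]2Oc3cc(/C=C/CO)cc(OC)c3O[C@@H]2CO)cc(O)c1O | target

Total step count: 10. Longest linear sequence: 10 steps (1 → 2 → 4 → 5 → 6 → 9 → 10 → 11 → 14 → 15 → 16).

Steps most likely to fail

First, step 7. The catalyst may not turn over on an olefin that is tetrasubstituted and carries two oxygen donors. Face selection may also be poor, or the formyl group may be reduced or decarbonylated and so poison the metal. The fallback uses known chemistry and replaces asymmetric catalysis by a racemic synthesis with enantiomer separation. Starting from 10, heterogeneous syn-hydrogenation (H2, Pd/C, EtOAc) is the established path from 2,3-disubstituted 1,4-benzodioxines to cis-dihydro compounds, and it should give the racemic cis acid F1. TMSCHN2 then converts it into the racemic cis methyl ester F2. The enantiomers of F2 are separated by preparative chromatography on a polysaccharide-carbamate chiral phase, because the formyl group rules out salt resolution with primary amines. The (2S,3S) enantiomer is 13, and the route is rejoined there at the ylide stage of step 8.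

Second, step 4. Regiocontrol may erode through alkylation at the meta OH. Halophilic attack of the phenoxide may debrominate the electrophile, or silyl transfer to the phenoxide may strip ring B. The fallback removes the choice between two hydroxyl groups and also bypasses step 5. Starting from 5, the single phenol of purchased 5-iodovanillin F3 is alkylated (KHCO3, DMF) to the iodoaryl ether keto ester F4. A copper-catalysed intramolecular O-arylation of its enolate (CuI, 1,10-phenanthroline, K3PO4, PhMe, 90 °C) then closes the dioxine ring and returns to the route at 9. This is the reaction type that turns 2-(2-halobenzyl) β-keto esters into 4H-chromenes. C-arylation is geometrically impossible here.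

Third, step 2. The electron-rich aryl group may migrate instead of hydride, conversion of the deactivated aldehyde may be sluggish, or the Lewis acid may erode the tert-butyl ester. The fallback replaces the diazo insertion by enolate chemistry. Starting from 2, addition of the lithium enolate of tert-butyl acetate (LDA, THF, −78 °C) should give the racemic β-hydroxy ester F5. Oxidation of F5 with Dess–Martin periodinane (CH2Cl2, NaHCO3) leads back to 4.

Further compounds
F1 | step 7 | racemic cis-6-formyl-8-methoxy-3-Ar-2,3-dihydro-1,4-benzodioxine-2-carboxylic acid (both enantiomers drawn) | COc1cc([C@@H]2Oc3cc(C=O)cc(OC)c3O[C@@H]2C(=O)O)cc(O[Si](C(C)C)(C(C)C)C(C)C)c1O[Si](C(C)C)(C(C)C)C(C)C.COc1cc([C@H]2Oc3cc(C=O)cc(OC)c3O[C@H]2C(=O)O)cc(O[Si](C(C)C)(C(C)C)C(C)C)c1O[Si](C(C)C)(C(C)C)C(C)C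
F2 | step 7 | racemic cis methyl 6-formyl-8-methoxy-3-Ar-2,3-dihydro-1,4-benzodioxine-2-carboxylate (both enantiomers drawn) | COc1cc([C@@H]2Oc3cc(C=O)cc(OC)c3O[C@@H]2C(=O)OC)cc(O[Si](C(C)C)(C(C)C)C(C)C)c1O[Si](C(C)C)(C(C)C)C(C)C.COc1cc([C@H]2Oc3cc(C=O)cc(OC)c3O[C@H]2C(=O)OC)cc(O[Si](C(C)C)(C(C)C)C(C)C)c1O[Si](C(C)C)(C(C)C)C(C)C
F3 | step 4 | 5-iodovanillin (4-hydroxy-3-iodo-5-methoxybenzaldehyde, bought) | COc1cc(C=O)cc(I)c1O
F4 | step 4 | tert-butyl 2-(4-formyl-2-iodo-6-methoxyphenoxy)-3-Ar-3-oxopropanoate (racemic) | COc1cc(C(=O)C(Oc2c(I)cc(C=O)cc2OC)C(=O)OC(C)(C)C)cc(O[Si](C(C)C)(C(C)C)C(C)C)c1O[Si](C(C)C)(C(C)C)C(C)C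
F5 | step 2 | tert-butyl 3-hydroxy-3-Ar-propanoate (racemic) | COc1cc(C(O)CC(=O)OC(C)(C)C)cc(O[Si](C(C)C)(C(C)C)C(C)C)c1O[Si](C(C)C)(C(C)C)C(C)C
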